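**Retrosynthetic overview**

1. Target 32 ← N-oxidation of the pyridone nitrogen of 29. The tetrahydropyran O1–C2 bond of 29 ← 6-exo oxa-Michael closure of the hydroxymethyl oxygen onto the quinone methide obtained by reducing the 3-acyl ketone of pyridone 26.
2. 26 ← cytochrome P450 ring expansion of 5-benzyl-3-acyltetramic acid 25 (new bond: pyridone C4–C5). The plan rests on the 4-hydroxy-5-phenyl-2-pyridone ring: N1, C6 and the phenyl-bearing C5 are the nitrogen, α-carbon and benzylic carbon of L-phenylalanine, and C4 is its carboxyl carbon.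
3. 25 ← Lacey–Dieckmann closure of the β-ketoamide assembled from trienoic acid 18, Meldrum's acid 19 and L-phenylalanine methyl ester 21.
4. 18 ← Stille union (C5–C6) of (Z)-iodide 9 with dienylstannane 15. Iodide 9 comes from copper-catalysed anti-carbomagnesiation of propargyl alcohol 3 by the Grignard reagent of 1, which fixes 4Z and brings the C2 centre. Stannane 15 comes from (R)-2-methylbutanoic acid 10 and brings the C10 centre.
5. Ring order: pyrrolidine-2,4-dione (step 12), then the pyridone by ring enlargement (step 14), then the tetrahydropyran (step 15); the N–OH group is introduced last (step 16).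

Key step: step 14

Assumption: the ring-expandase is taken from a fungal gene cluster for a phenylalanine-derived 5-phenyl-2-pyridone, so the head group of 25 is native to it and only the oxygenated chain is foreign; 1 and 10 are bought enantiopure.

**Route**

Step 1
Reactants: 1 (S)-3-bromo-2-methylpropan-1-ol
Product: 2 (S)-(3-bromo-2-methylpropoxy)(tert-butyl)dimethylsilane
Conditions: TBSCl, imidazole, CH2Cl2, 0 °C → rt
Reagents that add atoms: tert-butyldimethylsilyl chloride, CC(C)(C)[Si](C)(C)Cl
Why: Standard silyl ether formation on a primary alcohol; the stereocentre and the bromide are not involved.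

Step 2
Reactants: 2 (S)-(3-bromo-2-methylpropoxy)(tert-butyl)dimethylsilane; 3 prop-2-yn-1-ol (propargyl alcohol)
Product: 7 (2Z)-2-[(2R)-3-{[tert-butyl(dimethyl)silyl]oxy}-2-methylpropyl]-3-iodoprop-2-en-1-ol, via Grignard reagent 4 (not isolated), via bromomagnesium propargyl alkoxide 5 (not isolated), via cyclic alkenylmagnesium alkoxide 6 (not isolated)
Conditions: 2, Mg turnings, THF, rt → 45 °C; separately 3, MeMgBr (1.0 equiv), THF, −10 °C; combine (1.8 equiv of 4), CuI (10 mol%), 0 °C → rt; then I2 in THF, −20 °C → rt; aq. Na2S2O3/NH4Cl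
Reagents that add atoms: iodine, [I][I]
Why: Copper-catalysed anti-carbomagnesiation of the magnesium alkoxide of propargyl alcohol puts the alkyl group on the internal carbon and magnesium on the terminal carbon inside a five-membered chelate cis to the CH2O group, so iodinolysis with retention should give the (Z)-iodide as one alkene isomer, and the stereocentre β to magnesium in 4 is untouched.

Step 3
Reactants: 7 (2Z)-2-[(2R)-3-{[tert-butyl(dimethyl)silyl]oxy}-2-methylpropyl]-3-iodoprop-2-en-1-ol
Product: 8 tert-butyl{[(2R,4Z)-4-{[(tert-butyldiphenylsilyl)oxy]methyl}-5-iodo-2-methylpent-4-en-1-yl]oxy}dimethylsilane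
Conditions: TBDPSCl, imidazole, DMF, 0 °C → rt
Reagents that add atoms: tert-butyldiphenylsilyl chloride, CC(C)(C)[Si](Cl)(c1ccccc1)c1ccccc1
Why: Silyl ether formation on the allylic alcohol with the bulkier, more acid-stable group, chosen so that the two primary silyl ethers can be told apart in step 4.

Step 4
Reactants: 8 tert-butyl{[(2R,4Z)-4-{[(tert-butyldiphenylsilyl)oxy]methyl}-5-iodo-2-methylpent-4-en-1-yl]oxy}dimethylsilane
Product: 9 (2R,4Z)-4-{[(tert-butyldiphenylsilyl)oxy]methyl}-5-iodo-2-methylpent-4-en-1-ol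
Conditions: camphorsulfonic acid (10 mol%), MeOH/CH2Cl2 (1:1), 0 °C
Reagents that add atoms: none
Why: Acid-catalysed methanolysis (selective desilylation) cleaves a primary tert-butyldimethylsilyl ether far faster than a tert-butyldiphenylsilyl ether, and it is run here before the acid-sensitive triene exists.

Step 5
Reactants: 10 (R)-2-methylbutanoic acid
Product: 11 (R)-2-methylbutan-1-ol
Conditions: LiAlH4, Et2O, 0 °C → reflux; Fieser work-up; ether removed through a column
Reagents that add atoms: none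
Why: LiAlH4 reduction of a carboxylic acid to the primary alcohol proceeds through the carboxylate, which does not enolise, so the α-stereocentre is kept.

Step 6
Reactants: 11 (R)-2-methylbutan-1-ol
Product: 13 (1E,3R)-1-iodo-3-methylpent-1-ene, via (R)-2-methylbutanal 12 (not isolated)
Conditions: Dess–Martin periodinane, CH2Cl2, 0 °C → rt; cold filtered solution added to CrCl2 (6 equiv), CHI3 (2 equiv), THF/1,4-dioxane, 0 °C → rt, dark
Reagents that add atoms: iodoform, IC(I)I
Why: Dess–Martin oxidation gives the configurationally labile aldehyde, which is consumed at once in a Takai olefination, a non-basic reaction that should give the (E)-iodide and leave the α-stereocentre intact.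

Step 7
Reactants: 13 (1E,3R)-1-iodo-3-methylpent-1-ene; 14 (E)-1,2-bis(tributylstannyl)ethene
Product: 15 tributyl[(1E,3E,5R)-5-methylhepta-1,3-dien-1-yl]stannane
Conditions: 14 (3 equiv), PdCl2(MeCN)2 (5 mol%), DMF, rt, dark; chromatography on Et3N-deactivated silica
Reagents that add atoms: none
Why: Stille coupling at one tin of the distannane, with the excess of 14 suppressing double coupling; both alkene geometries are retained through oxidative addition and transmetallation.

Step 8
Reactants: 9 (2R,4Z)-4-{[(tert-butyldiphenylsilyl)oxy]methyl}-5-iodo-2-methylpent-4-en-1-ol; 15 tributyl[(1E,3E,5R)-5-methylhepta-1,3-dien-1-yl]stannane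
Product: 16 (2R,4Z,6E,8E,10R)-4-{[(tert-butyldiphenylsilyl)oxy]methyl}-2,10-dimethyldodeca-4,6,8-trien-1-ol
Conditions: Pd2(dba)3 (5 mol%), AsPh3 (20 mol%), degassed NMP, rt → 40 °C, dark
Reagents that add atoms: none
Why: Stille coupling of an alkenyl iodide with an alkenylstannane under base-free conditions proceeds with retention at both partners, so the (4Z,6E,8E)-triene follows directly from the geometries of 9 and 15, and the free hydroxyl is tolerated.

Step 9
Reactants: 16 (2R,4Z,6E,8E,10R)-4-{[(tert-butyldiphenylsilyl)oxy]methyl}-2,10-dimethyldodeca-4,6,8-trien-1-ol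
Product: 18 (2R,4Z,6E,8E,10R)-4-{[(tert-butyldiphenylsilyl)oxy]methyl}-2,10-dimethyldodeca-4,6,8-trienoic acid, via aldehyde 17 (not isolated)
Conditions: TEMPO (20 mol%), PhI(OAc)2 (2.5 equiv), MeCN/pH 7 phosphate buffer, 0 °C → rt
Reagents that add atoms: water, O
Why: Oxoammonium (TEMPO) oxidation takes the primary alcohol through aldehyde 17 and its hydrate to the acid under near-neutral conditions that should not touch the triene, the silyl ether or the α-stereocentre.

Step 10
Reactants: 18 (2R,4Z,6E,8E,10R)-4-{[(tert-butyldiphenylsilyl)oxy]methyl}-2,10-dimethyldodeca-4,6,8-trienoic acid; 19 Meldrum's acid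
Product: 20 5-[(2R,4Z,6E,8E,10R)-4-{[(tert-butyldiphenylsilyl)oxy]methyl}-1-hydroxy-2,10-dimethyldodeca-4,6,8-trien-1-ylidene]-2,2-dimethyl-1,3-dioxane-4,6-dione
Conditions: DCC (1.1 equiv), DMAP (1.5 equiv), CH2Cl2, 0 °C → rt; filtration; cold 5% KHSO4 wash
Reagents that add atoms: none
Why: Carbodiimide/DMAP C-acylation of Meldrum's acid by the activated acid gives the enolised acyl Meldrum's acid, a masked acylketene.

Step 11
Reactants: 20 acyl Meldrum's acid; 21 L-phenylalanine methyl ester hydrochloride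
Product: 23 methyl N-[(4R,6Z,8E,10E,12R)-6-{[(tert-butyldiphenylsilyl)oxy]methyl}-4,12-dimethyl-3-oxotetradeca-6,8,10-trienoyl]-L-phenylalaninate, via acylketene 22 (not isolated)
Conditions: Et3N (1.1 equiv), toluene, 80 °C, 2 h, argon
Reagents that add atoms: none
Why: Thermal retro-[4+2] loss of acetone and CO2 gives acylketene 22, which the amine traps as the β-ketoamide (aminolysis of an acyl Meldrum's acid); the amino acid centre is not touched, and the chain centre α′ to the ketone is shielded because the far more acidic C2 methylene enolises first.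

Step 12
Reactants: 23 β-ketoamide
Product: 24 (5S)-5-benzyl-3-[(2R,4Z,6E,8E,10R)-4-{[(tert-butyldiphenylsilyl)oxy]methyl}-2,10-dimethyldodeca-4,6,8-trienoyl]-4-hydroxy-1,5-dihydro-2H-pyrrol-2-one
Conditions: NaOMe (2.5 equiv), MeOH, rt; then cold 0.5 M HCl to pH 3, EtOAc
Reagents that add atoms: none
Why: Lacey–Dieckmann cyclisation, in which the β-ketoamide enolate attacks the methyl ester (5-exo-trig) and the product is held as its stable tetramate anion, which should protect both C5 and the chain α-centre from epimerisation at room temperature.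

Step 13
Reactants: 24 silyl-protected tetramic acid
Product: 25 (5S)-5-benzyl-4-hydroxy-3-[(2R,4Z,6E,8E,10R)-4-(hydroxymethyl)-2,10-dimethyldodeca-4,6,8-trienoyl]-1,5-dihydro-2H-pyrrol-2-one
Conditions: TBAF (3 equiv), AcOH (3 equiv), THF, 0 °C → rt; C18 chromatography; kept as the sodium salt
Reagents that add atoms: none
Why: Fluoride-mediated desilylation under acetic acid buffering frees the hydroxymethyl group without exposing the trienyl carbinol or the tetramic acid to strong acid or base.

Step 14
Reactants: 25 (5S)-5-benzyl-3-acyltetramic acid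
Product: 26 4-hydroxy-3-[(2R,4Z,6E,8E,10R)-4-(hydroxymethyl)-2,10-dimethyldodeca-4,6,8-trienoyl]-5-phenylpyridin-2(1H)-one
Conditions: recombinant cytochrome P450 ring-expandase (TenA/ApdE family, from a 5-phenyl-2-pyridone cluster) with its cytochrome P450 reductase, yeast microsomes; 25 (sodium salt, 0.2–0.5 mM, 2% DMSO), NADP+ (cat.), D-glucose, glucose dehydrogenase, air, potassium phosphate buffer pH 7.5, 28 °C; EtOAc extraction at pH 4
Reagents that add atoms: none
Why: The high-valent iron-oxo species of the enzyme (a tetravalent iron-oxo porphyrin radical cation) abstracts a hydrogen atom from the benzylic CH2 of 25; the benzylic radical (or the cation formed from it by electron transfer, or by rebound and ionisation) attacks the neighbouring ring carbon C4 to give a strained cyclopropane-type oxy intermediate that reopens with cleavage of the old C4–C5 bond, and loss of the second hydrogen from the former C5 aromatises the new ring. The closest known reaction type is the cytochrome P450 ring expansion of 5-benzyl- and 5-(4-hydroxybenzyl)-3-acyltetramic acids to 5-aryl-4-hydroxy-2-pyridones in fungal pyridone pathways, and in purely chemical terms it is a Dowd–Beckwith-type radical one-carbon ring enlargement (a semipinacol 1,2-acyl shift in the cationic variant). The pyridone ring is therefore closed by insertion of the benzylic carbon between C4 and C5 (3-exo attack followed by β-scission, a 1,2-shift) and not by an end-to-end cyclisation, so the five-membered lactam grows into the six-membered one and the new bond is pyridone C4–C5. No stereocentre is created: C5 of 25 becomes the sp2 carbon C6 of 26, and the (2R) and (10R) centres of the chain lie far from the site of oxidation. The step needs selectivity for the benzylic C–H bond over epoxidation of the triene and hydroxylation of its allylic positions; this should be secured by the active site, which binds the chelating tetramic acid head group and holds the benzyl group over the haem while the chain lies in the access channel, helped by the weakness of the benzylic C–H bond next to the amide-bearing carbon.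

Step 15
Reactants: 26 3-acyl-4-hydroxy-5-phenyl-2-pyridone
Product: 29 4-hydroxy-3-[(2R,3R,5Z)-3-methyl-5-[(2E,4E,6R)-6-methylocta-2,4-dien-1-ylidene]tetrahydro-2H-pyran-2-yl]-5-phenylpyridin-2(1H)-one, via carbinol 27 (not isolated), via quinone methide 28 (not isolated)
Conditions: NaBH4 (4 equiv), MeOH/THF, 0 °C; acetone quench; then AcOH to pH 5, rt → 40 °C
Reagents that add atoms: none
Why: Hydride reduction of the C-acyl ketone gives carbinol 27 (either epimer), which as a vinylogous acid loses water under mild acid to quinone methide 28, and 6-exo-trig oxa-Michael addition of the primary hydroxyl then closes the tetrahydropyran through a chair with the C3 methyl (brought in from 1) equatorial; because the closure is reversible under these conditions the 2,3-trans diequatorial (2R,3R) isomer should accumulate.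

Step 16
Reactants: 29 N–H pyridone
Product: 32 1,4-dihydroxy-3-[(2R,3R,5Z)-3-methyl-5-[(2E,4E,6R)-6-methylocta-2,4-dien-1-ylidene]tetrahydro-2H-pyran-2-yl]-5-phenylpyridin-2(1H)-one (CNP0190742.3), via bis-trimethylsilyl ether 30 (not isolated), via pyridine N-oxide 31 (not isolated)
Conditions: N,O-bis(trimethylsilyl)acetamide (4 equiv), CH2Cl2, rt; then MoO(O2)2(py)(HMPA) (1.5 equiv), CH2Cl2, 0 °C → rt, dark; aq. Na4EDTA/MeOH work-up; C18 chromatography
Reagents that add atoms: oxodiperoxomolybdenum(pyridine)(hexamethylphosphoric triamide), O=[Mo]12(OO1)OO2.c1ccncc1.CN(C)P(=O)(N(C)C)N(C)C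
Why: Silylation turns the pyridone into the 2,4-bis(silyloxy)pyridine, whose ring nitrogen should take an oxygen atom from a peroxo ligand of the coordinatively saturated molybdenum complex (N-oxidation of a silylated lactam to the cyclic hydroxamic acid), while the triene, which would need a free coordination site on the metal to be epoxidised, should be left; aqueous work-up removes the silyl groups and EDTA frees the product from molybdenum.

**Compound list**

1 | (S)-3-bromo-2-methylpropan-1-ol | BrC[C@@H](C)CO | starting material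
2 | (S)-(3-bromo-2-methylpropoxy)(tert-butyl)dimethylsilane | BrC[C@@H](C)CO[Si](C)(C)C(C)(C)C | intermediate
3 | prop-2-yn-1-ol (propargyl alcohol) | C#CCO | starting material
4 | (S)-[3-{[tert-butyl(dimethyl)silyl]oxy}-2-methylpropyl]magnesium bromide | Br[Mg]C[C@@H](C)CO[Si](C)(C)C(C)(C)C | intermediate (not isolated)
5 | bromomagnesium prop-2-yn-1-olate | C#CCO[Mg]Br | intermediate (not isolated)
6 | 4-[(2R)-3-{[tert-butyl(dimethyl)silyl]oxy}-2-methylpropyl]-2,5-dihydro-1,2-oxamagnesole | O1CC(C[C@@H](C)CO[Si](C)(C)C(C)(C)C)=C[Mg]1 | intermediate (not isolated)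
7 | (2Z)-2-[(2R)-3-{[tert-butyl(dimethyl)silyl]oxy}-2-methylpropyl]-3-iodoprop-2-en-1-ol | I/C=C(\CO)C[C@@H](C)CO[Si](C)(C)C(C)(C)C | intermediate
8 | tert-butyl{[(2R,4Z)-4-{[(tert-butyldiphenylsilyl)oxy]methyl}-5-iodo-2-methylpent-4-en-1-yl]oxy}dimethylsilane | I/C=C(\CO[Si](c1ccccc1)(c1ccccc1)C(C)(C)C)C[C@@H](C)CO[Si](C)(C)C(C)(C)C | intermediate
9 | (2R,4Z)-4-{[(tert-butyldiphenylsilyl)oxy]methyl}-5-iodo-2-methylpent-4-en-1-ol | I/C=C(\CO[Si](c1ccccc1)(c1ccccc1)C(C)(C)C)C[C@@H](C)CO | intermediate
10 | (R)-2-methylbutanoic acid | CC[C@@H](C)C(=O)O | starting material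
11 | (R)-2-methylbutan-1-ol | CC[C@@H](C)CO | intermediate
12 | (R)-2-methylbutanal | CC[C@@H](C)C=O | intermediate (not isolated)
13 | (1E,3R)-1-iodo-3-methylpent-1-ene | CC[C@@H](C)/C=C/I | intermediate
14 | (E)-1,2-bis(tributylstannyl)ethene | CCCC[Sn](CCCC)(CCCC)/C=C/[Sn](CCCC)(CCCC)CCCC | starting material
15 | tributyl[(1E,3E,5R)-5-methylhepta-1,3-dien-1-yl]stannane | CC[C@@H](C)/C=C/C=C/[Sn](CCCC)(CCCC)CCCC | intermediate
16 | (2R,4Z,6E,8E,10R)-4-{[(tert-butyldiphenylsilyl)oxy]methyl}-2,10-dimethyldodeca-4,6,8-trien-1-ol | CC[C@@H](C)/C=C/C=C/C=C(\CO[Si](c1ccccc1)(c1ccccc1)C(C)(C)C)C[C@@H](C)CO | intermediate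
17 | (2R,4Z,6E,8E,10R)-4-{[(tert-butyldiphenylsilyl)oxy]methyl}-2,10-dimethyldodeca-4,6,8-trienal | CC[C@@H](C)/C=C/C=C/C=C(\CO[Si](c1ccccc1)(c1ccccc1)C(C)(C)C)C[C@@H](C)C=O | intermediate (not isolated)
18 | (2R,4Z,6E,8E,10R)-4-{[(tert-butyldiphenylsilyl)oxy]methyl}-2,10-dimethyldodeca-4,6,8-trienoic acid | CC[C@@H](C)/C=C/C=C/C=C(\CO[Si](c1ccccc1)(c1ccccc1)C(C)(C)C)C[C@@H](C)C(=O)O | intermediate
19 | Meldrum's acid (2,2-dimethyl-1,3-dioxane-4,6-dione) | CC1(C)OC(=O)CC(=O)O1 | starting material
20 | 5-[(2R,4Z,6E,8E,10R)-4-{[(tert-butyldiphenylsilyl)oxy]methyl}-1-hydroxy-2,10-dimethyldodeca-4,6,8-trien-1-ylidene]-2,2-dimethyl-1,3-dioxane-4,6-dione | CC[C@@H](C)/C=C/C=C/C=C(\CO[Si](c1ccccc1)(c1ccccc1)C(C)(C)C)C[C@@H](C)C(O)=C1C(=O)OC(C)(C)OC1=O | intermediate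
21 | L-phenylalanine methyl ester hydrochloride | [Cl-].COC(=O)[C@@H]([NH3+])Cc1ccccc1 | starting material
22 | (4R,6Z,8E,10E,12R)-6-{[(tert-butyldiphenylsilyl)oxy]methyl}-4,12-dimethyltetradeca-1,6,8,10-tetraene-1,3-dione (acylketene) | CC[C@@H](C)/C=C/C=C/C=C(\CO[Si](c1ccccc1)(c1ccccc1)C(C)(C)C)C[C@@H](C)C(=O)C=C=O | intermediate (not isolated)
23 | methyl N-[(4R,6Z,8E,10E,12R)-6-{[(tert-butyldiphenylsilyl)oxy]methyl}-4,12-dimethyl-3-oxotetradeca-6,8,10-trienoyl]-L-phenylalaninate | CC[C@@H](C)/C=C/C=C/C=C(\CO[Si](c1ccccc1)(c1ccccc1)C(C)(C)C)C[C@@H](C)C(=O)CC(=O)N[C@@H](Cc1ccccc1)C(=O)OC | intermediate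
24 | (5S)-5-benzyl-3-[(2R,4Z,6E,8E,10R)-4-{[(tert-butyldiphenylsilyl)oxy]methyl}-2,10-dimethyldodeca-4,6,8-trienoyl]-4-hydroxy-1,5-dihydro-2H-pyrrol-2-one | CC[C@@H](C)/C=C/C=C/C=C(\CO[Si](c1ccccc1)(c1ccccc1)C(C)(C)C)C[C@@H](C)C(=O)C1=C(O)[C@H](Cc2ccccc2)NC1=O | intermediate
25 | (5S)-5-benzyl-4-hydroxy-3-[(2R,4Z,6E,8E,10R)-4-(hydroxymethyl)-2,10-dimethyldodeca-4,6,8-trienoyl]-1,5-dihydro-2H-pyrrol-2-one | CC[C@@H](C)/C=C/C=C/C=C(\CO)C[C@@H](C)C(=O)C1=C(O)[C@H](Cc2ccccc2)NC1=O | intermediate
26 | 4-hydroxy-3-[(2R,4Z,6E,8E,10R)-4-(hydroxymethyl)-2,10-dimethyldodeca-4,6,8-trienoyl]-5-phenylpyridin-2(1H)-one | CC[C@@H](C)/C=C/C=C/C=C(\CO)C[C@@H](C)C(=O)c1c(O)c(-c2ccccc2)c[nH]c1=O | intermediate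
27 | 4-hydroxy-3-[(2R,4Z,6E,8E,10R)-1-hydroxy-4-(hydroxymethyl)-2,10-dimethyldodeca-4,6,8-trien-1-yl]-5-phenylpyridin-2(1H)-one (both C1 epimers) | CC[C@@H](C)/C=C/C=C/C=C(\CO)C[C@@H](C)C(O)c1c(O)c(-c2ccccc2)c[nH]c1=O | intermediate (not isolated)
28 | 3-[(2R,4Z,6E,8E,10R)-4-(hydroxymethyl)-2,10-dimethyldodeca-4,6,8-trien-1-ylidene]-5-phenylpyridine-2,4(1H,3H)-dione (quinone methide) | CC[C@@H](C)/C=C/C=C/C=C(\CO)C[C@@H](C)C=C1C(=O)C(c2ccccc2)=CNC1=O | intermediate (not isolated)
29 | 4-hydroxy-3-[(2R,3R,5Z)-3-methyl-5-[(2E,4E,6R)-6-methylocta-2,4-dien-1-ylidene]tetrahydro-2H-pyran-2-yl]-5-phenylpyridin-2(1H)-one | CC[C@@H](C)/C=C/C=C/C=C1\CO[C@@H](c2c(O)c(-c3ccccc3)c[nH]c2=O)[C@H](C)C1 | intermediate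
30 | 3-[(2R,3R,5Z)-3-methyl-5-[(2E,4E,6R)-6-methylocta-2,4-dien-1-ylidene]tetrahydro-2H-pyran-2-yl]-5-phenyl-2,4-bis[(trimethylsilyl)oxy]pyridine | CC[C@@H](C)/C=C/C=C/C=C1\CO[C@@H](c2c(O[Si](C)(C)C)c(-c3ccccc3)cnc2O[Si](C)(C)C)[C@H](C)C1 | intermediate (not isolated)
31 | 3-[(2R,3R,5Z)-3-methyl-5-[(2E,4E,6R)-6-methylocta-2,4-dien-1-ylidene]tetrahydro-2H-pyran-2-yl]-5-phenyl-2,4-bis[(trimethylsilyl)oxy]pyridine 1-oxide | CC[C@@H](C)/C=C/C=C/C=C1\CO[C@@H](c2c(O[Si](C)(C)C)c(-c3ccccc3)c[n+]([O-])c2O[Si](C)(C)C)[C@H](C)C1 | intermediate (not isolated)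
32 | 1,4-dihydroxy-3-[(2R,3R,5Z)-3-methyl-5-[(2E,4E,6R)-6-methylocta-2,4-dien-1-ylidene]tetrahydro-2H-pyran-2-yl]-5-phenylpyridin-2(1H)-one (CNP0190742.3) | CC[C@@H](C)/C=C/C=C/C=C1\CO[C@@H](c2c(O)c(-c3ccccc3)cn(O)c2=O)[C@H](C)C1 | target

**Step count**

Total: 16 steps. Longest linear sequence: 13 steps (1 → 32 through steps 1–4 and 8–16); the stannane branch (steps 5–7) joins at step 8.

**Steps most likely to fail**

1. Step 14 (ring expansion). The enzyme may fail to bind or turn over a substrate whose chain is foreign to it, or the iron-oxo species may be diverted to epoxidation of the triene, to allylic hydroxylation, or to benzylic hydroxylation without the 1,2-shift. The fallback gives up the ring expansion and builds the pyridone separately; it sets out from 16 and comes back at 29. Alcohol 16 is oxidised with Dess–Martin periodinane to aldehyde 17, which is here isolated. TBAF/AcOH then removes the silyl group, and the hydroxy aldehyde closes to the lactol (3R,5Z)-3-methyl-5-[(2E,4E,6R)-6-methylocta-2,4-dien-1-ylidene]tetrahydro-2H-pyran-2-ol F1. In parallel, commercial 5-bromo-2,4-dimethoxypyridine is coupled with phenylboronic acid (Pd(PPh3)4, K2CO3, dioxane/water, 90 °C) to 2,4-dimethoxy-5-phenylpyridine F2, which is demethylated in molten pyridine hydrochloride to 4-hydroxy-5-phenylpyridin-2(1H)-one F3. Knoevenagel condensation of F1 (through its open hydroxy aldehyde form) with F3 under ethylenediammonium diacetate catalysis in EtOH at rt → 40 °C should give quinone methide 28, which closes to 29 as in step 15; the mild ammonium acetate catalyst is chosen to limit enolisation of the α-branched aldehyde. Step 16 then follows unchanged.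

2. Step 16 (N-hydroxylation). Oxygen transfer may go to the triene or the allylic ether instead of the ring nitrogen, silylation may be incomplete, and the product may be held back as a molybdenum chelate. The fallback replaces the chemical oxidant by biocatalysis; it sets out from 29 and comes back at 32. Compound 29 is incubated with the cytochrome P450 N-hydroxylase of the same pathway family (a TenB-type enzyme that converts N–H 2-pyridones into 1-hydroxy-2-pyridones), expressed with its reductase, under the NADPH-regenerating conditions of step 14. No new compound is made on the way.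

3. Step 2 (carbomagnesiation). Addition of the β-branched, silyloxy-bearing Grignard reagent to the alkoxide may be slow, so that deprotonation of the alkyne C–H and Wurtz coupling take over. The fallback sets the trisubstituted alkene by Z-selective olefination instead; it sets out from 2 and 12 and comes back at 16.
   - Bromide 2 alkylates the sodium salt of ethyl 2-(diphenoxyphosphoryl)acetate (NaH, NaI cat., DMSO, 50 °C) to give ethyl (4R)-5-{[tert-butyl(dimethyl)silyl]oxy}-2-(diphenoxyphosphoryl)-4-methylpentanoate F4.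
   - Aldehyde 12, taken from step 6 before the chromium stage, is extended with triethyl 4-phosphonocrotonate (LiN(SiMe3)2, THF, −78 → 0 °C) to ethyl (2E,4E,6R)-6-methylocta-2,4-dienoate F5. This is reduced with i-Bu2AlH to (2E,4E,6R)-6-methylocta-2,4-dien-1-ol F6 and oxidised with MnO2 to (2E,4E,6R)-6-methylocta-2,4-dienal F7.
   - Ando-type Horner–Wadsworth–Emmons reaction of F4 with F7 (NaH, THF, −78 → 0 °C) should give ethyl (2Z,4E,6E,8R)-2-[(2R)-3-{[tert-butyl(dimethyl)silyl]oxy}-2-methylpropyl]-8-methyldeca-2,4,6-trienoate F8, with the ester cis to the diene.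
   - i-Bu2AlH reduces F8 to (2Z,4E,6E,8R)-2-[(2R)-3-{[tert-butyl(dimethyl)silyl]oxy}-2-methylpropyl]-8-methyldeca-2,4,6-trien-1-ol F9. TBDPSCl/imidazole then gives tert-butyl{[(2R,4Z,6E,8E,10R)-4-{[(tert-butyldiphenylsilyl)oxy]methyl}-2,10-dimethyldodeca-4,6,8-trien-1-yl]oxy}dimethylsilane F10.
   - HF·pyridine in pyridine/THF at 0 °C cleaves the primary tert-butyldimethylsilyl ether selectively to give 16.

**Further compounds**

F1 | step 14 | (3R,5Z)-3-methyl-5-[(2E,4E,6R)-6-methylocta-2,4-dien-1-ylidene]tetrahydro-2H-pyran-2-ol | CC[C@@H](C)/C=C/C=C/C=C1\COC(O)[C@H](C)C1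
F2 | step 14 | 2,4-dimethoxy-5-phenylpyridine | COc1cc(OC)c(-c2ccccc2)cn1
F3 | step 14 | 4-hydroxy-5-phenylpyridin-2(1H)-one | O=c1cc(O)c(-c2ccccc2)c[nH]1
F0 | step 16 | none | none
F4 | step 2 | ethyl (4R)-5-{[tert-butyl(dimethyl)silyl]oxy}-2-(diphenoxyphosphoryl)-4-methylpentanoate | CCOC(=O)C(C[C@@H](C)CO[Si](C)(C)C(C)(C)C)P(=O)(Oc1ccccc1)Oc1ccccc1
F5 | step 2 | ethyl (2E,4E,6R)-6-methylocta-2,4-dienoate | CC[C@@H](C)/C=C/C=C/C(=O)OCC
F6 | step 2 | (2E,4E,6R)-6-methylocta-2,4-dien-1-ol | CC[C@@H](C)/C=C/C=C/CO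
F7 | step 2 | (2E,4E,6R)-6-methylocta-2,4-dienal | CC[C@@H](C)/C=C/C=C/C=O
F8 | step 2 | ethyl (2Z,4E,6E,8R)-2-[(2R)-3-{[tert-butyl(dimethyl)silyl]oxy}-2-methylpropyl]-8-methyldeca-2,4,6-trienoate | CC[C@@H](C)/C=C/C=C/C=C(\C(=O)OCC)C[C@@H](C)CO[Si](C)(C)C(C)(C)C
F9 | step 2 | (2Z,4E,6E,8R)-2-[(2R)-3-{[tert-butyl(dimethyl)silyl]oxy}-2-methylpropyl]-8-methyldeca-2,4,6-trien-1-ol | CC[C@@H](C)/C=C/C=C/C=C(\CO)C[C@@H](C)CO[Si](C)(C)C(C)(C)C
F10 | step 2 | tert-butyl{[(2R,4Z,6E,8E,10R)-4-{[(tert-butyldiphenylsilyl)oxy]methyl}-2,10-dimethyldodeca-4,6,8-trien-1-yl]oxy}dimethylsilane | CC[C@@H](C)/C=C/C=C/C=C(\CO[Si](c1ccccc1)(c1ccccc1)C(C)(C)C)C[C@@H](C)CO[Si](C)(C)C(C)(C)C
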